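**Plan**
- Retrosynthetic cuts, in order: C2–C3 and C3=C4 of the enyne (Sonogashira, Takai); the oxane bridge at O–C10 together with C9–Br (transannular bromoetherification); C5–C6 (allylation); the oxocane at O–C7 and C7–C8; the oxolane at O–C13 together with C12–Br; C9–C10 (vinyl Grignard).
- Enabling feature: the O–C13(Et)–C12(Br)–C11–C10 edge of the oxocane is a 3-bromo-2-ethyloxolane carrying a vinyl group (C9=C8) on C10, and C7 is an α-oxy carbon that can be delivered as a carbenoid.
- Forward order: dienol → bromo-oxolane (ring A, 5-endo) → five-to-eight ring expansion by C7 to the oxocene (ring B) → C6 side chain → oxane bridge (ring C) → E-enyne.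
- Stereochemistry: C10 of the dienol comes from a Sharpless kinetic resolution; it directs C12/C13 in the first bromoetherification and is then traded for C7 in the sigmatropic shift. C6 comes from the Brown reagent, C9/C10 from anti addition across the ring alkene, and the E C3=C4 bond from the Takai reaction.

Key step: step 5

Remark: carbons keep the chain numbering C1 (alkyne CH) to C15 (ethyl CH3) in every intermediate; the 2,8-cis oxocene ester is assumed to be the more stable C7 epimer, as is usual for cis-α,α'-disubstituted medium-ring ethers.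

Step 1
Reactants: 1 (E)-hex-3-en-1-ol
Product: 2 (E)-hex-3-enal
Conditions: Dess–Martin periodinane, NaHCO3, CH2Cl2, 0 °C to rt; carried on as a cold concentrated solution
Reagents that add atoms: none
Why: Dess–Martin oxidation under bicarbonate buffering is mild and non-basic enough to give the β,γ-unsaturated aldehyde without migration of the E double bond into conjugation.

Step 2
Reactants: 2 (E)-hex-3-enal; 3 vinylmagnesium bromide
Product: 4 rac-(5E)-octa-1,5-dien-3-ol
Conditions: THF, −78 to 0 °C; then aq NH4Cl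
Reagents that add atoms: none
Why: Grignard 1,2-addition to the aldehyde at low temperature outruns enolisation and should give the racemic allylic alcohol with the E alkene intact.

Step 3
Reactants: 4 rac-(5E)-octa-1,5-dien-3-ol
Product: 5 (3S,5E)-octa-1,5-dien-3-ol (recovered slow-reacting enantiomer)
Conditions: Ti(OiPr)4 (0.2 equiv), D-(−)-diisopropyl tartrate (0.25 equiv), t-BuOOH (0.6 equiv), 4 Å molecular sieves, CH2Cl2, −20 °C; stopped just past half conversion
Reagents that add atoms: none
Why: In this Sharpless kinetic resolution the D-(−)-tartrate catalyst epoxidises the vinyl group of the (R)-alcohol much faster than that of the (S)-alcohol, and the remote alkene is only homoallylic to the hydroxyl and reacts far more slowly, so the (S)-enantiomer should be recovered enantioenriched.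

Step 4
Reactants: 5 (3S,5E)-octa-1,5-dien-3-ol
Product: 6 (2R,3S,5S)-3-bromo-5-ethenyl-2-ethyloxolane
Conditions: NBS (1.1 equiv), MeCN, −20 to 0 °C, dark
Reagents that add atoms: N-bromosuccinimide, O=C1CCC(=O)N1Br
Why: In this 5-endo bromoetherification the more electron-rich E-disubstituted alkene is brominated and the hydroxyl attacks C13 anti to bromine, which fixes Br12 and Et13 trans, while a chair-like transition state with the C10 vinyl group pseudo-equatorial (the sense seen in iodocyclisations of E-homoallylic alcohols) should give the 2,5-trans ring, so that C10 sets C12 (S) and C13 (R).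

Step 5
Reactants: 6 (2R,3S,5S)-3-bromo-5-ethenyl-2-ethyloxolane; 7 ethyl diazoacetate
Product: 9 ethyl (2R,4Z,7S,8R)-7-bromo-8-ethyl-3,6,7,8-tetrahydro-2H-oxocine-2-carboxylate, via oxonium ylide 8 (not isolated)
Conditions: Cu(hfacac)2 (5 mol %), CH2Cl2, reflux; 7 (3 equiv) added by syringe pump over 10 h
Reagents that add atoms: none
Why: Proposed new method: Cu(hfacac)2, an electrophilic divalent copper catalyst, converts 7 into a copper carbenoid that is captured by a lone pair of the ring oxygen of 6 on the face carrying the vinyl group (anti to the C13 ethyl group) to give oxonium ylide 8, whose carbanion carbon (C7) then bonds to the vinyl terminus (C8) in a concerted [2,3]-sigmatropic shift through a five-membered envelope while the allylic O–C10 bond breaks. The closest known reactions are the three-atom [2,3] ring expansion of 2-vinyl cyclic sulfonium ylides and the copper- or rhodium-carbenoid oxonium-ylide [2,3] shift of acyclic allylic ethers; carrying both over to the oxygen of a 2-vinyl oxolane is the untested element. The eight-membered ring is not closed end to end but arises by enlargement of the oxolane through a ring-fused five-membered transition state, and the alternative that would give a trans-cyclooctene is too strained, so the C9=C10 alkene should be cis. The new C7 centre is controlled by the C10 centre of 6, which is consumed in the shift (chirality transfer): with the ylide carbon cis to vinyl and trans to ethyl, the ester sits exo to the oxolane ring in the envelope, which places the C7 and C13 substituents cis across oxygen (7R), while C12 and C13 pass through untouched. The step needs ylide formation to outrun cyclopropanation of the vinyl group and carbene dimerisation; the electron-poor hexafluoroacetylacetonate ligand, the inductively deactivated allylic alkene and slow addition of 7 should secure this, and any C7 epimer should be correctable by DBU equilibration of the α-alkoxy ester.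

Step 6
Reactants: 9 ethyl (2R,4Z,7S,8R)-7-bromo-8-ethyl-3,6,7,8-tetrahydro-2H-oxocine-2-carboxylate
Product: 10 (2R,4Z,7S,8R)-7-bromo-8-ethyl-3,6,7,8-tetrahydro-2H-oxocine-2-carbaldehyde
Conditions: i-Bu2AlH (1.1 equiv), CH2Cl2, −78 °C; then aq potassium sodium tartrate; used crude at once
Reagents that add atoms: none
Why: Partial reduction of an α-alkoxy ester with i-Bu2AlH at −78 °C stops at the chelated aluminium hemiacetal, which releases the aldehyde only on work-up, and the secondary bromide and ring alkene are inert under these conditions.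

Step 7
Reactants: 10 (2R,4Z,7S,8R)-7-bromo-8-ethyl-3,6,7,8-tetrahydro-2H-oxocine-2-carbaldehyde
Product: 11 (1R)-1-[(2R,4Z,7S,8R)-7-bromo-8-ethyl-3,6,7,8-tetrahydro-2H-oxocin-2-yl]but-3-en-1-ol
Conditions: (+)-Ipc2BOMe, allylmagnesium bromide, Et2O, 0 °C to rt; then 10, −78 °C; HOCH2CH2NH2 work-up
Reagents that add atoms: allylmagnesium bromide, C=CC[Mg]Br (allyl group, passed on through B-allyldiisopinocampheylborane made in the flask)
Why: In this Brown allylation the allylborane from (+)-Ipc2BOMe adds through a closed chair transition state to the Re face of the aldehyde under reagent control, overriding the Felkin bias of the α-alkoxy aldehyde and setting C6 as R, syn to the C7 ether oxygen.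

Step 8
Reactants: 11 (1R)-1-[(2R,4Z,7S,8R)-7-bromo-8-ethyl-3,6,7,8-tetrahydro-2H-oxocin-2-yl]but-3-en-1-ol
Product: 12 (1R,3R,4S,6S,8R,10S)-4,10-dibromo-3-ethyl-8-(prop-2-en-1-yl)-2,7-dioxabicyclo[4.2.2]decane
Conditions: NBS (1.05 equiv), CH2Cl2, −20 °C, dark
Reagents that add atoms: N-bromosuccinimide, O=C1CCC(=O)N1Br
Why: In this transannular bromoetherification NBS brominates the more nucleophilic cis ring alkene on the face remote from the C7 side chain and the C6 hydroxyl opens the bromonium ion at C10 in a six-membered closure anti to bromine, the mode by which 6-hydroxy oxocenes of this natural-product family cyclise, which sets C10 (S) and C9 (S); the monosubstituted allyl alkene should react more slowly.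

Step 9
Reactants: 12 (1R,3R,4S,6S,8R,10S)-4,10-dibromo-3-ethyl-8-(prop-2-en-1-yl)-2,7-dioxabicyclo[4.2.2]decane
Product: 14 [(1R,3R,4S,6S,8R,10S)-4,10-dibromo-3-ethyl-2,7-dioxabicyclo[4.2.2]decan-8-yl]acetaldehyde, via ozonide 13 (not isolated)
Conditions: O3, CH2Cl2, −78 °C; then PPh3, −78 °C to rt
Reagents that add atoms: ozone, [O-][O+]=O
Why: Ozonolysis with reductive work-up cleaves the only remaining alkene to the aldehyde, and ethers and secondary bromides are inert to ozone at −78 °C.

Step 10
Reactants: 14 [(1R,3R,4S,6S,8R,10S)-4,10-dibromo-3-ethyl-2,7-dioxabicyclo[4.2.2]decan-8-yl]acetaldehyde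
Product: 15 (1R,3R,4S,6S,8R,10S)-4,10-dibromo-3-ethyl-8-[(2E)-3-iodoprop-2-en-1-yl]-2,7-dioxabicyclo[4.2.2]decane
Conditions: CrCl2 (6 equiv), CHI3 (2 equiv), THF, 0 °C to rt
Reagents that add atoms: iodoform, IC(I)I
Why: In this Takai olefination the geminal dichromium reagent formed from CHI3 and divalent chromium adds to the aldehyde and eliminates to the E vinyl iodide under non-basic conditions that should spare the β-alkoxy aldehyde and the unactivated secondary bromides.

Step 11
Reactants: 15 (1R,3R,4S,6S,8R,10S)-4,10-dibromo-3-ethyl-8-[(2E)-3-iodoprop-2-en-1-yl]-2,7-dioxabicyclo[4.2.2]decane; 16 trimethylsilylacetylene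
Product: 17 trimethyl{(3E)-5-[(1R,3R,4S,6S,8R,10S)-4,10-dibromo-3-ethyl-2,7-dioxabicyclo[4.2.2]decan-8-yl]pent-3-en-1-yn-1-yl}silane
Conditions: Pd(PPh3)4 (5 mol %), CuI (10 mol %), Et3N, THF, rt
Reagents that add atoms: none
Why: Sonogashira coupling of a vinyl iodide proceeds at room temperature with retention of the E geometry, and zerovalent palladium does not insert into unactivated secondary alkyl bromides under these conditions.

Step 12
Reactants: 17 trimethyl{(3E)-5-[(1R,3R,4S,6S,8R,10S)-4,10-dibromo-3-ethyl-2,7-dioxabicyclo[4.2.2]decan-8-yl]pent-3-en-1-yn-1-yl}silane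
Product: 18 (1R,3R,4S,6S,8R,10S)-4,10-dibromo-3-ethyl-8-[(2E)-pent-2-en-4-yn-1-yl]-2,7-dioxabicyclo[4.2.2]decane
Conditions: K2CO3 (0.2 equiv), MeOH, 0 °C to rt
Reagents that add atoms: none
Why: Carbonate-catalysed methanolysis of the alkynyl C–Si bond is selective for the silylalkyne and mild enough to leave both β-bromo ethers untouched.

**Compound list**
1 | (E)-hex-3-en-1-ol | CC/C=C/CCO | starting material
2 | (E)-hex-3-enal | CC/C=C/CC=O | intermediate
3 | vinylmagnesium bromide | C=C[Mg]Br | starting material
4 | rac-(5E)-octa-1,5-dien-3-ol | CC/C=C/CC(O)C=C | intermediate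
5 | (3S,5E)-octa-1,5-dien-3-ol | CC/C=C/C[C@H](O)C=C | intermediate
6 | (2R,3S,5S)-3-bromo-5-ethenyl-2-ethyloxolane | CC[C@H]1O[C@H](C=C)C[C@@H]1Br | intermediate
7 | ethyl diazoacetate | CCOC(=O)C=[N+]=[N-] | starting material
8 | (2R,3S,5S)-3-bromo-5-ethenyl-1-(2-ethoxy-2-oxoethan-1-id-1-yl)-2-ethyloxolan-1-ium, the oxonium ylide with the carbanion carbon on the ring face of the vinyl group (oxygen configuration not written in the SMILES) | CC[C@H]1[O+]([CH-]C(=O)OCC)[C@H](C=C)C[C@@H]1Br | intermediate (not isolated)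
9 | ethyl (2R,4Z,7S,8R)-7-bromo-8-ethyl-3,6,7,8-tetrahydro-2H-oxocine-2-carboxylate | CCOC(=O)[C@H]1C/C=C\C[C@H](Br)[C@@H](CC)O1 | intermediate
10 | (2R,4Z,7S,8R)-7-bromo-8-ethyl-3,6,7,8-tetrahydro-2H-oxocine-2-carbaldehyde | O=C[C@H]1C/C=C\C[C@H](Br)[C@@H](CC)O1 | intermediate
11 | (1R)-1-[(2R,4Z,7S,8R)-7-bromo-8-ethyl-3,6,7,8-tetrahydro-2H-oxocin-2-yl]but-3-en-1-ol | C=CC[C@@H](O)[C@H]1C/C=C\C[C@H](Br)[C@@H](CC)O1 | intermediate
12 | (1R,3R,4S,6S,8R,10S)-4,10-dibromo-3-ethyl-8-(prop-2-en-1-yl)-2,7-dioxabicyclo[4.2.2]decane | C=CC[C@H]1O[C@H]2C[C@H](Br)[C@@H](CC)O[C@@H]1C[C@@H]2Br | intermediate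
13 | 3-{[(1R,3R,4S,6S,8R,10S)-4,10-dibromo-3-ethyl-2,7-dioxabicyclo[4.2.2]decan-8-yl]methyl}-1,2,4-trioxolane (secondary ozonide, both epimers at the trioxolane carbon) | C1OC(OO1)C[C@H]2O[C@H]3C[C@H](Br)[C@@H](CC)O[C@@H]2C[C@@H]3Br | intermediate (not isolated)
14 | [(1R,3R,4S,6S,8R,10S)-4,10-dibromo-3-ethyl-2,7-dioxabicyclo[4.2.2]decan-8-yl]acetaldehyde | O=CC[C@H]1O[C@H]2C[C@H](Br)[C@@H](CC)O[C@@H]1C[C@@H]2Br | intermediate
15 | (1R,3R,4S,6S,8R,10S)-4,10-dibromo-3-ethyl-8-[(2E)-3-iodoprop-2-en-1-yl]-2,7-dioxabicyclo[4.2.2]decane | I/C=C/C[C@H]1O[C@H]2C[C@H](Br)[C@@H](CC)O[C@@H]1C[C@@H]2Br | intermediate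
16 | trimethylsilylacetylene | C[Si](C)(C)C#C | starting material
17 | trimethyl{(3E)-5-[(1R,3R,4S,6S,8R,10S)-4,10-dibromo-3-ethyl-2,7-dioxabicyclo[4.2.2]decan-8-yl]pent-3-en-1-yn-1-yl}silane | C[Si](C)(C)C#C/C=C/C[C@H]1O[C@H]2C[C@H](Br)[C@@H](CC)O[C@@H]1C[C@@H]2Br | intermediate
18 | (1R,3R,4S,6S,8R,10S)-4,10-dibromo-3-ethyl-8-[(2E)-pent-2-en-4-yn-1-yl]-2,7-dioxabicyclo[4.2.2]decane | C#C/C=C/C[C@H]1O[C@H]2C[C@H](Br)[C@@H](CC)O[C@@H]1C[C@@H]2Br | target

**Totals and risks**
Total step count: 12. Longest linear sequence: 12 steps (from 1; the route is fully linear).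

Steps most likely to fail:

1. Step 5 (the new method). Carbene transfer to the vinyl group (cyclopropanation) or carbene dimerisation may outpace ylide formation at the hindered, inductively deactivated ether oxygen, or the ylide may collapse by [1,2] shift. The fallback uses known chemistry only, sets out from 6 and returns at 9 by ring-closing metathesis. Ozonolysis of 6 with NaBH4 work-up gives [(2S,4S,5R)-4-bromo-5-ethyloxolan-2-yl]methanol F1, and I2, PPh3 and imidazole convert it into (2R,3S,5S)-3-bromo-2-ethyl-5-(iodomethyl)oxolane F2. Zinc dust in warm ethanol inserts into the primary C–I bond, and the β-alkoxy organozinc fragments (Boord-type reductive ring opening), faster than any reaction at the secondary bromide, to (3R,4S)-4-bromohept-6-en-3-ol F3. Rh2(OAc)4-catalysed O–H insertion of 7 gives ethyl {[(3R,4S)-4-bromohept-6-en-3-yl]oxy}acetate F4. Deprotonation with LiN(SiMe3)2 and alkylation with allyl iodide (THF, −78 °C) gives ethyl 2-{[(3R,4S)-4-bromohept-6-en-3-yl]oxy}pent-4-enoate F5 as a pair of C2 epimers. Ring-closing metathesis with second-generation Grubbs catalyst (CH2Cl2, reflux, high dilution) forms the C9=C10 bond and gives 9 together with ethyl (2S,4Z,7S,8R)-7-bromo-8-ethyl-3,6,7,8-tetrahydro-2H-oxocine-2-carboxylate F6, which is separated and equilibrated toward 9 with DBU.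

2. Step 8. Chemoselectivity between the two alkenes may be lost: the same hydroxyl can close 5-endo onto a bromonium ion of the allyl group (the mode exploited in step 4), and excess reagent would then brominate both sites. The fallback sets out from 10 and returns at 14 with a side chain that carries no second alkene. Chelation-controlled Mukaiyama aldol addition of 1-(tert-butyldimethylsilyloxy)-1-(ethylsulfanyl)ethene to 10 (MgBr2·OEt2, CH2Cl2, −78 °C, acidic work-up) should give the syn adduct S-ethyl (3R)-3-[(2R,4Z,7S,8R)-7-bromo-8-ethyl-3,6,7,8-tetrahydro-2H-oxocin-2-yl]-3-hydroxypropanethioate F7 with the same 6R configuration. NBS then closes the oxane on the only alkene present to give S-ethyl [(1R,3R,4S,6S,8R,10S)-4,10-dibromo-3-ethyl-2,7-dioxabicyclo[4.2.2]decan-8-yl]ethanethioate F8. i-Bu2AlH (CH2Cl2, −78 °C) reduces the thioester to aldehyde 14, which also makes the ozonolysis unnecessary.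

3. Step 4. Bromine transfer is less reversible than iodine transfer, so facial selectivity relative to C10 may be poor and the 2,5-cis oxolane, which carries the wrong C12/C13 configuration into the key step, may form alongside 6. The fallback sets out from 5 and returns at 6 with C12/C13 set by a reagent instead of by the substrate. Shi epoxidation of 5 with the enantiomer of the fructose-derived ketone (KHSO5, K2CO3 buffer, MeCN/dimethoxymethane, 0 °C) should epoxidise only the E-disubstituted alkene to (2S)-1-[(2S,3S)-3-ethyloxiran-2-yl]but-3-en-2-ol F9. Camphorsulfonic acid closes the oxolane by 5-endo opening at C13 with inversion to (2R,3S,5S)-5-ethenyl-2-ethyloxolan-3-ol F10. Mitsunobu inversion with 4-nitrobenzoic acid gives (2R,3R,5S)-5-ethenyl-2-ethyloxolan-3-yl 4-nitrobenzoate F11, and methanolysis (K2CO3, MeOH) gives (2R,3R,5S)-5-ethenyl-2-ethyloxolan-3-ol F12. Appel bromination (CBr4, P(n-C8H17)3, toluene, 70 °C) inverts C12 a second time and gives 6.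

**Further compounds**
F1 | step 5 | [(2S,4S,5R)-4-bromo-5-ethyloxolan-2-yl]methanol | CC[C@H]1O[C@H](CO)C[C@@H]1Br
F2 | step 5 | (2R,3S,5S)-3-bromo-2-ethyl-5-(iodomethyl)oxolane | CC[C@H]1O[C@H](CI)C[C@@H]1Br
F3 | step 5 | (3R,4S)-4-bromohept-6-en-3-ol | CC[C@@H](O)[C@@H](Br)CC=C
F4 | step 5 | ethyl {[(3R,4S)-4-bromohept-6-en-3-yl]oxy}acetate | CCOC(=O)CO[C@H](CC)[C@@H](Br)CC=C
F5 | step 5 | ethyl 2-{[(3R,4S)-4-bromohept-6-en-3-yl]oxy}pent-4-enoate (both C2 epimers) | C=CCC(O[C@H](CC)[C@@H](Br)CC=C)C(=O)OCC
F6 | step 5 | ethyl (2S,4Z,7S,8R)-7-bromo-8-ethyl-3,6,7,8-tetrahydro-2H-oxocine-2-carboxylate | CCOC(=O)[C@@H]1C/C=C\C[C@H](Br)[C@@H](CC)O1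
F7 | step 8 | S-ethyl (3R)-3-[(2R,4Z,7S,8R)-7-bromo-8-ethyl-3,6,7,8-tetrahydro-2H-oxocin-2-yl]-3-hydroxypropanethioate | CCSC(=O)C[C@@H](O)[C@H]1C/C=C\C[C@H](Br)[C@@H](CC)O1
F8 | step 8 | S-ethyl [(1R,3R,4S,6S,8R,10S)-4,10-dibromo-3-ethyl-2,7-dioxabicyclo[4.2.2]decan-8-yl]ethanethioate | CCSC(=O)C[C@H]1O[C@H]2C[C@H](Br)[C@@H](CC)O[C@@H]1C[C@@H]2Br
F9 | step 4 | (2S)-1-[(2S,3S)-3-ethyloxiran-2-yl]but-3-en-2-ol | CC[C@@H]1O[C@H]1C[C@H](O)C=C
F10 | step 4 | (2R,3S,5S)-5-ethenyl-2-ethyloxolan-3-ol | CC[C@H]1O[C@H](C=C)C[C@@H]1O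
F11 | step 4 | (2R,3R,5S)-5-ethenyl-2-ethyloxolan-3-yl 4-nitrobenzoate | CC[C@H]1O[C@H](C=C)C[C@H]1OC(=O)c1ccc(cc1)[N+](=O)[O-]
F12 | step 4 | (2R,3R,5S)-5-ethenyl-2-ethyloxolan-3-ol | CC[C@H]1O[C@H](C=C)C[C@H]1O
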